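**Plan**

Target numbering: ring C1 (tertiary carbinol, bears the chain C1′–C16′), C2, C3 (secondary carbinol), C4=C5, C6. Enabling feature: C1 is homoallylic to the cis ring alkene (C1–C6–C5=C4), carries oxygen and carries C1′, which can be a carboxyl carbon. This is the retron of a Claisen shift from an ester oxygen on C4, i.e. of a six-membered lactone O–C1′(=O)–C1–C2–C3–C4 bearing a vinyl group (C5=C6) on C4.
Cuts: C1′–C2′ (Grignard reagent + spiro-epoxide), C12′=C13′ (Wittig), ring bond C1–C6 (retro-Ireland–Claisen to the lactone), C1–C2 (glycolate enolate + triflate), C3–C4 (γ-alkoxyallylboration).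
Forward: acyclic C2–C6 unit → δ-lactone ring → cyclohexene ring by the [3,3] shift (the only carbocycle-forming event) → spiro-epoxide → C15 chain joined → desilylation.
Stereochemistry: C3 and the lactone carbinol C4 come from a reagent-controlled syn-alkoxyallylboration; C1 by suprafacial chirality transfer from C4 across the lactone; C4=C5 is cis by the ring; C12′=C13′ is Z from a lithium-free Wittig reaction.

Key step: step 6

Remark on the chemistry: (+)-Ipc2BOMe denotes the B-methoxydiisopinocampheylborane made from (−)-α-pinene, and its usual sense of induction (allyl transfer to the Re face of an unbranched aldehyde) is assumed. Compounds 11–13 are mixtures of epimers at the benzyloxy-bearing carbon, which is planarised in step 6. Compound names use their own locants.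

Step 1
Reactants: 1 (tert-butyldimethylsilyloxy)acetaldehyde; 2 3-(methoxymethoxy)prop-1-ene
Product: 5 (2S,3S)-1-[(tert-butyldimethylsilyl)oxy]-3-(methoxymethoxy)pent-4-en-2-ol, via allylborane 3 (not isolated), via borinate adduct 4 (not isolated)
Conditions: 2, s-BuLi, THF, −78 °C; (+)-Ipc2BOMe; BF3·OEt2; then 1, −78 °C; NaOH, H2O2, 0 °C → rt
Reagents that add atoms: none
Why: Asymmetric γ-alkoxyallylboration (Brown-type allylboration with a diisopinocampheylborane): the Z-configured allylborane 3 adds through a closed chair transition state, so the Z geometry should give the syn ether–alcohol pair while the isopinocampheyl groups derived from (−)-α-pinene direct the allyl unit to the Re face of 1, setting both new stereocentres as (2S,3S) before the boron bonds are cleaved oxidatively.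

Step 2
Reactants: 5 (2S,3S)-1-[(tert-butyldimethylsilyl)oxy]-3-(methoxymethoxy)pent-4-en-2-ol
Product: 6 (3S,4S)-4,5-bis[(tert-butyldimethylsilyl)oxy]-3-(methoxymethoxy)pent-1-ene
Conditions: TBSCl, imidazole, DMAP (cat.), DMF, rt
Reagents that add atoms: tert-butyldimethylsilyl chloride, CC(C)(C)[Si](C)(C)Cl
Why: Standard silyl ether formation (silylation of a secondary alcohol with the silyl chloride and imidazole) that leaves the acetal and the primary silyl ether untouched and creates no stereocentre.

Step 3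
Reactants: 6 (3S,4S)-4,5-bis[(tert-butyldimethylsilyl)oxy]-3-(methoxymethoxy)pent-1-ene
Product: 7 (2S,3S)-2-[(tert-butyldimethylsilyl)oxy]-3-(methoxymethoxy)pent-4-en-1-ol
Conditions: HF·pyridine, pyridine, THF, 0 °C
Reagents that add atoms: none
Why: Chemoselective desilylation: buffered HF·pyridine cleaves the unhindered primary silyl ether much faster than the secondary one flanked by two branched carbons, and the acetal is inert to fluoride.

Step 4
Reactants: 7 (2S,3S)-2-[(tert-butyldimethylsilyl)oxy]-3-(methoxymethoxy)pent-4-en-1-ol; 8 methyl 2-(benzyloxy)acetate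
Product: 11 methyl (4S,5S)-2-(benzyloxy)-4-[(tert-butyldimethylsilyl)oxy]-5-(methoxymethoxy)hept-6-enoate (both C2 epimers), via triflate 9 (not isolated), via lithium enolate 10 (not isolated)
Conditions: 7, Tf2O, 2,6-lutidine, CH2Cl2, −78 °C; separately 8, LiN(i-Pr)2, THF, −78 °C; combine, THF/DMPU, −78 → −40 °C
Reagents that add atoms: none
Why: Ester enolate alkylation (SN2) with a primary triflate, an electrophile reactive enough at −78 °C to outrun self-condensation and Wittig rearrangement of the α-benzyloxy enolate; the new benzyloxy-bearing stereocentre is not controlled and need not be, because it is planarised in step 6.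

Step 5
Reactants: 11 methyl (4S,5S)-2-(benzyloxy)-4-[(tert-butyldimethylsilyl)oxy]-5-(methoxymethoxy)hept-6-enoate
Product: 13 (5S,6S)-3-(benzyloxy)-5-[(tert-butyldimethylsilyl)oxy]-6-ethenyloxan-2-one (both C3 epimers), via hydroxy ester 12 (not isolated)
Conditions: Me2BBr, CH2Cl2, −78 °C; aq. NaHCO3/THF; then PPTS (cat.), toluene, 60 °C
Reagents that add atoms: none
Why: Lewis-acid cleavage of the methoxymethyl acetal with Me2BBr (silyl ether, benzyl ether and ester are inert at −78 °C) followed by acid-catalysed lactonisation (intramolecular transesterification), which can give only the six-membered lactone because the C4 oxygen is silylated; C4 and C5 are untouched and become C5 and C6 of 13 with the silyloxy and vinyl groups cis.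

Step 6
Reactants: 13 (5S,6S)-3-(benzyloxy)-5-[(tert-butyldimethylsilyl)oxy]-6-ethenyloxan-2-one
Product: 16 (1S,5S)-1-(benzyloxy)-5-[(tert-butyldimethylsilyl)oxy]cyclohex-3-ene-1-carboxylic acid, via silyl ketene acetal 14 (not isolated), via trimethylsilyl ester 15 (not isolated)
Conditions: Me3SiCl/Et3N, then LiN(i-Pr)2, THF, −78 °C → rt; toluene, 105 °C; then H2O, aq. citric acid
Reagents that add atoms: none
Why: Ireland–Claisen rearrangement of a lactone: LiN(i-Pr)2 removes the only acidic proton (C3–H, so both C3 epimers of 13 converge) and Me3SiCl traps the enolate as the cyclic ketene acetal 14, whose geometry is fixed by the ring. On heating, 14 undergoes a concerted suprafacial [3,3]-sigmatropic shift in which the bond from C3 to the vinyl terminus forms as the allylic C6–O1 bond breaks; the closest known reaction type is the Ireland–Claisen conversion of 6-alkenyl lactone silyl ketene acetals into cycloalkenecarboxylic acids. The cyclohexene ring closes through a boat-like, bicyclo[2.2.2]octane-shaped transition state (the only one the six-membered lactone can reach), which places the new alkene cis inside the ring and turns the lactone carbonyl into the exocyclic carboxyl group. The new quaternary stereocentre is controlled by C6 of the lactone: the vinyl group can reach C3 only across the ring face it occupies, so the C–C bond is made on the face that the ring oxygen leaves. Because the C5 silyloxy group is cis to the vinyl group, this puts the carboxyl group trans and the benzyloxy group cis to the silyloxy group, i.e. (1S,5S). The step needs only this face selectivity and clean O-silylation, which the ring constraint, a vinyl group that can go axial with the silyloxy group equatorial, and in situ trapping of the enolate should secure.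

Step 7
Reactants: 16 (1S,5S)-1-(benzyloxy)-5-[(tert-butyldimethylsilyl)oxy]cyclohex-3-ene-1-carboxylic acid
Product: 17 [(1S,5S)-1-(benzyloxy)-5-[(tert-butyldimethylsilyl)oxy]cyclohex-3-en-1-yl]methanol
Conditions: LiAlH4, THF, 0 °C → rt; H2O, aq. NaOH
Reagents that add atoms: none
Why: Hydride reduction of a carboxylic acid to the primary alcohol with LiAlH4, which leaves the isolated ring alkene, the benzyl ether and the silyl ether intact and touches no stereocentre.

Step 8
Reactants: 17 [(1S,5S)-1-(benzyloxy)-5-[(tert-butyldimethylsilyl)oxy]cyclohex-3-en-1-yl]methanol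
Product: 18 (1S,5S)-5-[(tert-butyldimethylsilyl)oxy]-1-(hydroxymethyl)cyclohex-3-en-1-ol
Conditions: Li/4,4′-di-tert-butylbiphenyl (preformed radical anion), THF, −78 °C; aq. NH4Cl
Reagents that add atoms: none
Why: Reductive debenzylation by single-electron transfer (arene radical anion, dissolving-metal type), chosen because hydrogenolysis would saturate the ring alkene; at −78 °C the benzyl C–O bond should cleave well before the isolated alkene or the silyl ether is affected, and the carbinol C–O bond is not broken.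

Step 9
Reactants: 18 (1S,5S)-5-[(tert-butyldimethylsilyl)oxy]-1-(hydroxymethyl)cyclohex-3-en-1-ol
Product: 20 tert-butyldimethyl{[(3S,7S)-1-oxaspiro[2.5]oct-5-en-7-yl]oxy}silane, via monotosylate 19 (not isolated)
Conditions: TsCl, Et3N, DMAP (cat.), CH2Cl2, 0 °C; then K2CO3, MeOH, rt
Reagents that add atoms: none
Why: Selective sulfonylation of the primary hydroxyl of the 1,2-diol followed by intramolecular Williamson etherification (3-exo-tet) by the tertiary alkoxide; the tertiary C–O bond is retained, so the configuration at the spiro carbon is that of 18.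

Step 10
Reactants: 21 1-bromo-4-phenylbutane
Product: 22 (4-phenylbutyl)triphenylphosphonium bromide
Conditions: PPh3, MeCN, reflux
Reagents that add atoms: triphenylphosphine, c1ccc(cc1)P(c1ccccc1)c1ccccc1
Why: Quaternisation of triphenylphosphine by a primary alkyl bromide (SN2), the standard entry to a Wittig salt.

Step 11
Reactants: 23 11-bromoundecan-1-ol
Product: 24 11-bromoundecanal
Conditions: TEMPO (10 mol %), PhI(OAc)2, CH2Cl2, rt
Reagents that add atoms: none
Why: Oxoammonium-mediated (TEMPO) oxidation of a primary alcohol with PhI(OAc)2 as terminal oxidant stops cleanly at the aldehyde and does not affect the alkyl bromide.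

Step 12
Reactants: 22 (4-phenylbutyl)triphenylphosphonium bromide; 24 11-bromoundecanal
Product: 26 [(4Z)-15-bromopentadec-4-en-1-yl]benzene, via ylide 25 (not isolated)
Conditions: 22, NaN(SiMe3)2, THF, −78 → 0 °C; then 24, −78 °C → rt
Reagents that add atoms: none
Why: Wittig olefination of an aldehyde with a non-stabilised ylide under lithium-free conditions, which proceeds through the kinetically favoured cis-oxaphosphetane and should therefore give the Z alkene; at −78 °C the ylide adds to the aldehyde far faster than it is alkylated by the primary bromide.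

Step 13
Reactants: 26 [(4Z)-15-bromopentadec-4-en-1-yl]benzene; 20 tert-butyldimethyl{[(3S,7S)-1-oxaspiro[2.5]oct-5-en-7-yl]oxy}silane
Product: 28 (1S,5S)-5-[(tert-butyldimethylsilyl)oxy]-1-[(12Z)-16-phenylhexadec-12-en-1-yl]cyclohex-3-en-1-ol, via Grignard reagent 27 (not isolated)
Conditions: 26, Mg, THF, rt → 40 °C; CuI (copper iodide, 10 mol %), −30 °C; then 20, −30 → 0 °C; aq. NH4Cl
Reagents that add atoms: none
Why: Copper-catalysed ring opening of a 2,2-disubstituted epoxide by a Grignard reagent (SN2 at the unhindered CH2 terminus), which makes the C1′–C2′ bond and releases the tertiary alcohol without touching either stereocentre; the ring alkene is homoallylic to the epoxide, so no SN2′ pathway is open.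

Step 14
Reactants: 28 (1S,5S)-5-[(tert-butyldimethylsilyl)oxy]-1-[(12Z)-16-phenylhexadec-12-en-1-yl]cyclohex-3-en-1-ol
Product: 29 (1S,3S)-1-[(12Z)-16-phenylhexadec-12-en-1-yl]cyclohex-4-ene-1,3-diol
Conditions: Bu4NF, THF, 0 °C → rt
Reagents that add atoms: none
Why: Fluoride-induced cleavage of the silyl ether (Si–F bond formation) frees the allylic alcohol under conditions that leave both alkenes and the stereocentres unchanged.

**Compound list**

1 | (tert-butyldimethylsilyloxy)acetaldehyde | CC(C)(C)[Si](C)(C)OCC=O | starting material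
2 | 3-(methoxymethoxy)prop-1-ene | C=CCOCOC | starting material
3 | [(Z)-3-(methoxymethoxy)prop-2-en-1-yl]bis(isopinocampheyl)borane, isopinocampheyl groups from (−)-α-pinene | COCO/C=C\CB([C@H]1C[C@H]2C[C@H](C2(C)C)[C@@H]1C)[C@H]1C[C@H]2C[C@H](C2(C)C)[C@@H]1C | intermediate (not isolated)
4 | (2S,3S)-1-[(tert-butyldimethylsilyl)oxy]-3-(methoxymethoxy)pent-4-en-2-yl bis(isopinocampheyl)borinate | CC(C)(C)[Si](C)(C)OC[C@H](OB([C@H]1C[C@H]2C[C@H](C2(C)C)[C@@H]1C)[C@H]1C[C@H]2C[C@H](C2(C)C)[C@@H]1C)[C@@H](OCOC)C=C | intermediate (not isolated)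
5 | (2S,3S)-1-[(tert-butyldimethylsilyl)oxy]-3-(methoxymethoxy)pent-4-en-2-ol | CC(C)(C)[Si](C)(C)OC[C@H](O)[C@@H](OCOC)C=C | intermediate
6 | (3S,4S)-4,5-bis[(tert-butyldimethylsilyl)oxy]-3-(methoxymethoxy)pent-1-ene | CC(C)(C)[Si](C)(C)OC[C@H](O[Si](C)(C)C(C)(C)C)[C@@H](OCOC)C=C | intermediate
7 | (2S,3S)-2-[(tert-butyldimethylsilyl)oxy]-3-(methoxymethoxy)pent-4-en-1-ol | OC[C@H](O[Si](C)(C)C(C)(C)C)[C@@H](OCOC)C=C | intermediate
8 | methyl 2-(benzyloxy)acetate | COC(=O)COCc1ccccc1 | starting material
9 | (2S,3S)-2-[(tert-butyldimethylsilyl)oxy]-3-(methoxymethoxy)pent-4-en-1-yl trifluoromethanesulfonate | FC(F)(F)S(=O)(=O)OC[C@H](O[Si](C)(C)C(C)(C)C)[C@@H](OCOC)C=C | intermediate (not isolated)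
10 | lithium enolate of methyl 2-(benzyloxy)acetate | COC(O[Li])=COCc1ccccc1 | intermediate (not isolated)
11 | methyl (4S,5S)-2-(benzyloxy)-4-[(tert-butyldimethylsilyl)oxy]-5-(methoxymethoxy)hept-6-enoate, C2 epimers | COC(=O)C(OCc1ccccc1)C[C@H](O[Si](C)(C)C(C)(C)C)[C@@H](OCOC)C=C | intermediate
12 | methyl (4S,5S)-2-(benzyloxy)-4-[(tert-butyldimethylsilyl)oxy]-5-hydroxyhept-6-enoate, C2 epimers | COC(=O)C(OCc1ccccc1)C[C@H](O[Si](C)(C)C(C)(C)C)[C@@H](O)C=C | intermediate (not isolated)
13 | (5S,6S)-3-(benzyloxy)-5-[(tert-butyldimethylsilyl)oxy]-6-ethenyloxan-2-one, C3 epimers | C=C[C@@H]1OC(=O)C(OCc2ccccc2)C[C@@H]1O[Si](C)(C)C(C)(C)C | intermediate (precursor of the key step)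
14 | (2S,3S)-5-(benzyloxy)-3-[(tert-butyldimethylsilyl)oxy]-2-ethenyl-6-[(trimethylsilyl)oxy]-3,4-dihydro-2H-pyran | C=C[C@@H]1OC(O[Si](C)(C)C)=C(OCc2ccccc2)C[C@@H]1O[Si](C)(C)C(C)(C)C | intermediate (not isolated)
15 | trimethylsilyl (1S,5S)-1-(benzyloxy)-5-[(tert-butyldimethylsilyl)oxy]cyclohex-3-ene-1-carboxylate | CC(C)(C)[Si](C)(C)O[C@@H]1C=CC[C@@](OCc2ccccc2)(C(=O)O[Si](C)(C)C)C1 | intermediate (not isolated)
16 | (1S,5S)-1-(benzyloxy)-5-[(tert-butyldimethylsilyl)oxy]cyclohex-3-ene-1-carboxylic acid | CC(C)(C)[Si](C)(C)O[C@@H]1C=CC[C@@](OCc2ccccc2)(C(=O)O)C1 | intermediate (product of the key step)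
17 | [(1S,5S)-1-(benzyloxy)-5-[(tert-butyldimethylsilyl)oxy]cyclohex-3-en-1-yl]methanol | CC(C)(C)[Si](C)(C)O[C@@H]1C=CC[C@@](OCc2ccccc2)(CO)C1 | intermediate
18 | (1S,5S)-5-[(tert-butyldimethylsilyl)oxy]-1-(hydroxymethyl)cyclohex-3-en-1-ol | CC(C)(C)[Si](C)(C)O[C@@H]1C=CC[C@@](O)(CO)C1 | intermediate
19 | [(1S,5S)-5-[(tert-butyldimethylsilyl)oxy]-1-hydroxycyclohex-3-en-1-yl]methyl 4-methylbenzenesulfonate | CC(C)(C)[Si](C)(C)O[C@@H]1C=CC[C@@](O)(COS(=O)(=O)c2ccc(C)cc2)C1 | intermediate (not isolated)
20 | tert-butyldimethyl{[(3S,7S)-1-oxaspiro[2.5]oct-5-en-7-yl]oxy}silane | CC(C)(C)[Si](C)(C)O[C@@H]1C=CC[C@@]2(CO2)C1 | intermediate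
21 | 1-bromo-4-phenylbutane | BrCCCCc1ccccc1 | starting material
22 | (4-phenylbutyl)triphenylphosphonium bromide | [Br-].c1ccc(cc1)[P+](CCCCc1ccccc1)(c1ccccc1)c1ccccc1 | intermediate
23 | 11-bromoundecan-1-ol | OCCCCCCCCCCCBr | starting material
24 | 11-bromoundecanal | O=CCCCCCCCCCCBr | intermediate
25 | (4-phenylbutylidene)triphenylphosphorane | c1ccc(cc1)P(=CCCCc1ccccc1)(c1ccccc1)c1ccccc1 | intermediate (not isolated)
26 | [(4Z)-15-bromopentadec-4-en-1-yl]benzene | BrCCCCCCCCCC/C=C\CCCc1ccccc1 | intermediate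
27 | [(11Z)-15-phenylpentadec-11-en-1-yl]magnesium bromide | Br[Mg]CCCCCCCCCC/C=C\CCCc1ccccc1 | intermediate (not isolated)
28 | (1S,5S)-5-[(tert-butyldimethylsilyl)oxy]-1-[(12Z)-16-phenylhexadec-12-en-1-yl]cyclohex-3-en-1-ol | CC(C)(C)[Si](C)(C)O[C@@H]1C=CC[C@@](O)(CCCCCCCCCCC/C=C\CCCc2ccccc2)C1 | intermediate
29 | (1S,3S)-1-[(12Z)-16-phenylhexadec-12-en-1-yl]cyclohex-4-ene-1,3-diol | O[C@@H]1C=CC[C@@](O)(CCCCCCCCCCC/C=C\CCCc2ccccc2)C1 | target

**Step count and risks**

Total steps: 14. Longest linear sequence: 11 steps (1–9, 13, 14); steps 10–12 build the side chain in parallel.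

Steps most likely to fail:

Step 6. The lithium enolate of 13 may condense or be C-silylated, and the boat-type transition state may demand a temperature at which ketene acetal 14 degrades. The fallback makes the same C–C bond one oxidation level lower and without any enolate. It sets out from 13, which is reduced with i-Bu2AlH (CH2Cl2, −78 °C) to the lactol (5S,6S)-3-(benzyloxy)-5-[(tert-butyldimethylsilyl)oxy]-6-ethenyloxan-2-ol F1. This is dehydrated through its anomeric mesylate F2 (MsCl, Et3N, then DBU) to the enol ether (2S,3S)-5-(benzyloxy)-3-[(tert-butyldimethylsilyl)oxy]-2-ethenyl-3,4-dihydro-2H-pyran F3. Thermolysis of F3 (o-dichlorobenzene, about 220 °C, sealed tube) is an aliphatic Claisen rearrangement of a 2-vinyl-dihydropyran and should give, by the same boat-type chirality transfer, the aldehyde (1S,5S)-1-(benzyloxy)-5-[(tert-butyldimethylsilyl)oxy]cyclohex-3-ene-1-carbaldehyde F4. Reduction with NaBH4 (MeOH, 0 °C) comes back to the route at 17.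

Step 4. The triflate 9 may decompose through participation of the neighbouring acetal oxygen, or the glycolate enolate 10 may be alkylated too slowly and rearrange. The fallback makes the chain C–C bond before the stereocentres and sets out from 8 (reusing 2 through reagent 3). Allylation of 8 (LiN(i-Pr)2, allyl bromide, THF, −78 °C) gives methyl 2-(benzyloxy)pent-4-enoate F5, and ozonolysis (O3, CH2Cl2, −78 °C; PPh3) gives methyl 2-(benzyloxy)-4-oxobutanoate F6. γ-Alkoxyallylboration of F6 with 3 (buffered NaBO3 work-up) should give the hydroxy ester methyl (4S,5S)-2-(benzyloxy)-4-hydroxy-5-(methoxymethoxy)hept-6-enoate F7, which is allowed to close (PPTS) to the γ-lactone (5S)-3-(benzyloxy)-5-[(1S)-1-(methoxymethoxy)prop-2-en-1-yl]oxolan-2-one F8. Opening with MeNH(OMe)·HCl and Al(CH3)3 gives the hydroxy Weinreb amide (4S,5S)-2-(benzyloxy)-4-hydroxy-N-methoxy-5-(methoxymethoxy)-N-methylhept-6-enamide F9, which is silylated at once (TBSOTf, 2,6-lutidine) to the silyl ether F10. Me2BBr then removes the acetal to give the δ-hydroxy amide F11, and acid (CSA, toluene, 60 °C) closes the δ-lactone, coming back to the route at 13.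

Step 13. Magnesium halide may rearrange epoxide 20 to an aldehyde or open it to a halohydrin before the cuprate attacks. The fallback joins the chain through a sulfone-stabilised carbanion and sets out from 26 and 20. Displacement of bromide in 26 with PhSO2Na (DMF, 60 °C) gives the sulfone [(11Z)-15-phenylpentadec-11-ene-1-sulfonyl]benzene F12. Its lithio derivative (n-BuLi, THF, −78 °C, then BF3·OEt2) should open 20 at the CH2 terminus to the hydroxy sulfone (1S,5S)-1-[(12Z)-2-(benzenesulfonyl)-16-phenylhexadec-12-en-1-yl]-5-[(tert-butyldimethylsilyl)oxy]cyclohex-3-en-1-ol F13 (epimers at the sulfonyl-bearing carbon). Reductive desulfonylation (sodium amalgam Na(Hg), Na2HPO4, MeOH, −20 °C) comes back to the route at 28.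

**Further compounds**

F1 | step 6 | (5S,6S)-3-(benzyloxy)-5-[(tert-butyldimethylsilyl)oxy]-6-ethenyloxan-2-ol | C=C[C@@H]1OC(O)C(OCc2ccccc2)C[C@@H]1O[Si](C)(C)C(C)(C)C
F2 | step 6 | (5S,6S)-3-(benzyloxy)-5-[(tert-butyldimethylsilyl)oxy]-6-ethenyloxan-2-yl methanesulfonate | C=C[C@@H]1OC(OS(C)(=O)=O)C(OCc2ccccc2)C[C@@H]1O[Si](C)(C)C(C)(C)C
F3 | step 6 | (2S,3S)-5-(benzyloxy)-3-[(tert-butyldimethylsilyl)oxy]-2-ethenyl-3,4-dihydro-2H-pyran | C=C[C@@H]1OC=C(OCc2ccccc2)C[C@@H]1O[Si](C)(C)C(C)(C)C
F4 | step 6 | (1S,5S)-1-(benzyloxy)-5-[(tert-butyldimethylsilyl)oxy]cyclohex-3-ene-1-carbaldehyde | CC(C)(C)[Si](C)(C)O[C@@H]1C=CC[C@@](OCc2ccccc2)(C=O)C1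
F5 | step 4 | methyl 2-(benzyloxy)pent-4-enoate | COC(=O)C(CC=C)OCc1ccccc1
F6 | step 4 | methyl 2-(benzyloxy)-4-oxobutanoate | COC(=O)C(CC=O)OCc1ccccc1
F7 | step 4 | methyl (4S,5S)-2-(benzyloxy)-4-hydroxy-5-(methoxymethoxy)hept-6-enoate | COC(=O)C(OCc1ccccc1)C[C@H](O)[C@@H](OCOC)C=C
F8 | step 4 | (5S)-3-(benzyloxy)-5-[(1S)-1-(methoxymethoxy)prop-2-en-1-yl]oxolan-2-one | C=C[C@H](OCOC)[C@@H]1CC(OCc2ccccc2)C(=O)O1
F9 | step 4 | (4S,5S)-2-(benzyloxy)-4-hydroxy-N-methoxy-5-(methoxymethoxy)-N-methylhept-6-enamide | CON(C)C(=O)C(OCc1ccccc1)C[C@H](O)[C@@H](OCOC)C=C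
F10 | step 4 | (4S,5S)-2-(benzyloxy)-4-[(tert-butyldimethylsilyl)oxy]-N-methoxy-5-(methoxymethoxy)-N-methylhept-6-enamide | CON(C)C(=O)C(OCc1ccccc1)C[C@H](O[Si](C)(C)C(C)(C)C)[C@@H](OCOC)C=C
F11 | step 4 | (4S,5S)-2-(benzyloxy)-4-[(tert-butyldimethylsilyl)oxy]-5-hydroxy-N-methoxy-N-methylhept-6-enamide | CON(C)C(=O)C(OCc1ccccc1)C[C@H](O[Si](C)(C)C(C)(C)C)[C@@H](O)C=C
F12 | step 13 | [(11Z)-15-phenylpentadec-11-ene-1-sulfonyl]benzene | O=S(=O)(CCCCCCCCCC/C=C\CCCc1ccccc1)c1ccccc1
F13 | step 13 | (1S,5S)-1-[(12Z)-2-(benzenesulfonyl)-16-phenylhexadec-12-en-1-yl]-5-[(tert-butyldimethylsilyl)oxy]cyclohex-3-en-1-ol | CC(C)(C)[Si](C)(C)O[C@@H]1C=CC[C@@](O)(CC(CCCCCCCCC/C=C\CCCc2ccccc2)S(=O)(=O)c2ccccc2)C1
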